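**Assumption:** the target has no stereocentre and no stereogenic double bond, so there is no enantiomer to select; stereocentres in intermediates 5, 6, 14 and 17 are racemic and are removed again later.

## Retrosynthetic overview

1. Target 19 ⇐ tetra-O-benzyl ether 18 by global hydrogenolysis.
2. Each ArCH2–Ar bond of 18 ⇐ aryllithium (from an aryl bromide) + 4-(benzyloxy)benzaldehyde 12, then ionic deoxygenation of the diaryl carbinol; done twice from dibromide 11.
3. Dibromide 11 ⇐ dibromination of dihydropinosylvin dibenzyl ether 10 ⇐ dihydropinosylvin 9.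
4. The central resorcinol ring of 9 is the only ring built (the three outer benzene rings are bought in 1 and 12): key intermolecular Michael addition of dimethyl malonate 4 to enone 3, intramolecular Claisen ring closure, then aromatisation with decarboxylation.
5. Enone 3 ⇐ 3-phenylpropanal 1 + acetonyl ylide 2 (Wittig).

## Route

**Step 1**
Reactants: 1 3-phenylpropanal; 2 1-(triphenylphosphoranylidene)propan-2-one
Product: 3 (E)-6-phenylhex-3-en-2-one
Conditions: toluene, 80 °C, 12 h
Reagents that add atoms: none
Why: Wittig olefination with a ketone-stabilised ylide is chemoselective for the aldehyde and gives the (E)-enone; no stereocentre is formed.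

**Step 2**
Reactants: 3 (E)-6-phenylhex-3-en-2-one; 4 dimethyl malonate
Product: 6 methyl 2-hydroxy-4-oxo-6-(2-phenylethyl)cyclohex-2-ene-1-carboxylate, via Michael adduct 5 (not isolated)
Conditions: NaOMe (1.1 equiv), MeOH, reflux, 4 h; then aq HCl to pH 2, 0 °C
Reagents that add atoms: none
Why: Intermolecular Michael addition of the malonate anion to the enone β-carbon joins the two fragments, and an in-flask intramolecular Claisen (Dieckmann-type) condensation of the methyl-ketone enolate onto one ester closes the six-membered 1,3-dione ring (the olivetol-type annulation), driven by formation of the stabilised sodium enolate; the two ring stereocentres form as a racemic, mainly trans mixture and are erased in step 3.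

**Step 3**
Reactants: 6 methyl 2-hydroxy-4-oxo-6-(2-phenylethyl)cyclohex-2-ene-1-carboxylate
Product: 9 5-(2-phenylethyl)benzene-1,3-diol (dihydropinosylvin), via aryl ester 7 (not isolated), via resorcylic acid 8 (not isolated)
Conditions: Br2 (1.0 equiv), DMF, 0 °C to rt; then 80 °C, then 150 °C, 8 h
Reagents that add atoms: none
Why: Halogenation–dehydrohalogenation aromatisation (α-bromination between the two carbonyls, loss of HBr) gives the resorcylate ester, bromide then cleaves the methyl ester by SN2 on heating and the 2,4-dihydroxybenzoic acid decarboxylates thermally; no stereocentre remains.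

**Step 4**
Reactants: 9 5-(2-phenylethyl)benzene-1,3-diol
Product: 10 1,3-bis(benzyloxy)-5-(2-phenylethyl)benzene
Conditions: BnBr (2.3 equiv), K2CO3 (3 equiv), DMF, 50 °C
Reagents that add atoms: benzyl bromide BrCc1ccccc1
Why: Williamson ether synthesis on both phenols with a mild carbonate base in a polar aprotic solvent favours O- over C-alkylation; no stereocentre is involved.

**Step 5**
Reactants: 10 1,3-bis(benzyloxy)-5-(2-phenylethyl)benzene
Product: 11 1,5-bis(benzyloxy)-2,4-dibromo-3-(2-phenylethyl)benzene
Conditions: NBS (2.05 equiv), MeCN, 0 °C to rt, dark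
Reagents that add atoms: N-bromosuccinimide O=C1CCC(=O)N1Br
Why: Electrophilic aromatic bromination goes to the two equivalent positions para to one benzyloxy group and ortho to the other (those flanking the side chain), while the shielded position between the two alkoxy groups reacts last and the unactivated phenyl rings are untouched; no stereocentre is involved.

**Step 6**
Reactants: 11 1,5-bis(benzyloxy)-2,4-dibromo-3-(2-phenylethyl)benzene; 12 4-(benzyloxy)benzaldehyde
Product: 14 [4,6-bis(benzyloxy)-3-bromo-2-(2-phenylethyl)phenyl][4-(benzyloxy)phenyl]methanol (racemic), via aryllithium 13 (not isolated)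
Conditions: n-BuLi (1.05 equiv), THF, −78 °C, 20 min; then 12 (1.1 equiv), −78 to −20 °C; aq NH4Cl
Reagents that add atoms: none
Why: Bromine–lithium exchange at −78 °C is faster than any deprotonation and stops after one exchange (the two bromines are meta, so no aryne can form), and the aryllithium adds 1,2 to the non-enolisable aldehyde; the new carbinol centre is racemic and is removed in step 7.

**Step 7**
Reactants: 14 [4,6-bis(benzyloxy)-3-bromo-2-(2-phenylethyl)phenyl][4-(benzyloxy)phenyl]methanol
Product: 15 1,5-bis(benzyloxy)-2-[4-(benzyloxy)benzyl]-4-bromo-3-(2-phenylethyl)benzene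
Conditions: Et3SiH (3 equiv), TFA (10 equiv), CH2Cl2, 0 °C, 1 h
Reagents that add atoms: none
Why: Ionic hydrogenation: TFA ionises the doubly benzylic alcohol to a strongly stabilised diarylmethyl cation that excess Et3SiH reduces much faster than it can alkylate the unactivated phenyl of the side chain, while aryl benzyl ethers and the aryl bromide survive; the stereocentre is destroyed.

**Step 8**
Reactants: 15 1,5-bis(benzyloxy)-2-[4-(benzyloxy)benzyl]-4-bromo-3-(2-phenylethyl)benzene; 12 4-(benzyloxy)benzaldehyde
Product: 17 {4,6-bis(benzyloxy)-3-[4-(benzyloxy)benzyl]-2-(2-phenylethyl)phenyl}[4-(benzyloxy)phenyl]methanol (racemic), via aryllithium 16 (not isolated)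
Conditions: n-BuLi (1.1 equiv), THF, −78 °C, 15 min; then 12 (1.2 equiv), −78 to 0 °C; aq NH4Cl
Reagents that add atoms: none
Why: Second bromine–lithium exchange followed by 1,2-addition to the aldehyde; at −78 °C exchange outruns deprotonation of the diarylmethane CH2, and the racemic carbinol centre is removed in step 9.

**Step 9**
Reactants: 17 {4,6-bis(benzyloxy)-3-[4-(benzyloxy)benzyl]-2-(2-phenylethyl)phenyl}[4-(benzyloxy)phenyl]methanol
Product: 18 1,5-bis(benzyloxy)-2,4-bis[4-(benzyloxy)benzyl]-3-(2-phenylethyl)benzene
Conditions: Et3SiH (3 equiv), TFA (10 equiv), CH2Cl2, 0 °C, 1 h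
Reagents that add atoms: none
Why: Ionic hydrogenation of the second diaryl carbinol via its stabilised benzylic cation, as in step 7; it gives the symmetrical, achiral bis(diarylmethane).

**Step 10**
Reactants: 18 1,5-bis(benzyloxy)-2,4-bis[4-(benzyloxy)benzyl]-3-(2-phenylethyl)benzene
Product: 19 4,6-bis(4-hydroxybenzyl)-5-(2-phenylethyl)benzene-1,3-diol (target)
Conditions: H2 (1 atm), Pd/C (10 wt% Pd), EtOAc–MeOH (1:1), rt
Reagents that add atoms: none
Why: Catalytic hydrogenolysis cleaves the four benzylic C–O bonds under neutral conditions while the diarylmethane C–C bonds and the arene rings are inert at 1 atm; the product is achiral.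

## Compound list

1 | 3-phenylpropanal | O=CCCc1ccccc1 | starting material
2 | 1-(triphenylphosphoranylidene)propan-2-one | CC(=O)C=P(c1ccccc1)(c1ccccc1)c1ccccc1 | starting material
3 | (E)-6-phenylhex-3-en-2-one | CC(=O)/C=C/CCc1ccccc1 | intermediate
4 | dimethyl malonate | COC(=O)CC(=O)OC | starting material
5 | dimethyl 2-(5-oxo-1-phenylhexan-3-yl)propanedioate (Michael adduct; racemic; not isolated) | CC(=O)CC(CCc1ccccc1)C(C(=O)OC)C(=O)OC | intermediate
6 | methyl 2-hydroxy-4-oxo-6-(2-phenylethyl)cyclohex-2-ene-1-carboxylate (racemic; mainly trans at C1/C6) | COC(=O)C1C(CCc2ccccc2)CC(=O)C=C1O | intermediate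
7 | methyl 2,4-dihydroxy-6-(2-phenylethyl)benzoate (aryl ester; not isolated) | COC(=O)c1c(O)cc(O)cc1CCc1ccccc1 | intermediate
8 | 2,4-dihydroxy-6-(2-phenylethyl)benzoic acid (resorcylic acid; not isolated) | OC(=O)c1c(O)cc(O)cc1CCc1ccccc1 | intermediate
9 | 5-(2-phenylethyl)benzene-1,3-diol (dihydropinosylvin) | Oc1cc(O)cc(CCc2ccccc2)c1 | intermediate
10 | 1,3-bis(benzyloxy)-5-(2-phenylethyl)benzene | C(Oc1cc(OCc2ccccc2)cc(CCc2ccccc2)c1)c1ccccc1 | intermediate
11 | 1,5-bis(benzyloxy)-2,4-dibromo-3-(2-phenylethyl)benzene | Brc1c(OCc2ccccc2)cc(OCc2ccccc2)c(Br)c1CCc1ccccc1 | intermediate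
12 | 4-(benzyloxy)benzaldehyde | O=Cc1ccc(OCc2ccccc2)cc1 | starting material
13 | [4,6-bis(benzyloxy)-3-bromo-2-(2-phenylethyl)phenyl]lithium (not isolated) | [Li]c1c(OCc2ccccc2)cc(OCc2ccccc2)c(Br)c1CCc1ccccc1 | intermediate
14 | [4,6-bis(benzyloxy)-3-bromo-2-(2-phenylethyl)phenyl][4-(benzyloxy)phenyl]methanol (racemic) | OC(c1ccc(OCc2ccccc2)cc1)c1c(OCc2ccccc2)cc(OCc2ccccc2)c(Br)c1CCc1ccccc1 | intermediate
15 | 1,5-bis(benzyloxy)-2-[4-(benzyloxy)benzyl]-4-bromo-3-(2-phenylethyl)benzene | Brc1c(OCc2ccccc2)cc(OCc2ccccc2)c(Cc2ccc(OCc3ccccc3)cc2)c1CCc1ccccc1 | intermediate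
16 | {4,6-bis(benzyloxy)-3-[4-(benzyloxy)benzyl]-2-(2-phenylethyl)phenyl}lithium (not isolated) | [Li]c1c(OCc2ccccc2)cc(OCc2ccccc2)c(Cc2ccc(OCc3ccccc3)cc2)c1CCc1ccccc1 | intermediate
17 | {4,6-bis(benzyloxy)-3-[4-(benzyloxy)benzyl]-2-(2-phenylethyl)phenyl}[4-(benzyloxy)phenyl]methanol (racemic) | OC(c1ccc(OCc2ccccc2)cc1)c1c(OCc2ccccc2)cc(OCc2ccccc2)c(Cc2ccc(OCc3ccccc3)cc2)c1CCc1ccccc1 | intermediate
18 | 1,5-bis(benzyloxy)-2,4-bis[4-(benzyloxy)benzyl]-3-(2-phenylethyl)benzene | C(c1ccc(OCc2ccccc2)cc1)c1c(OCc2ccccc2)cc(OCc2ccccc2)c(Cc2ccc(OCc3ccccc3)cc2)c1CCc1ccccc1 | intermediate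
19 | 4,6-bis(4-hydroxybenzyl)-5-(2-phenylethyl)benzene-1,3-diol (achiral) | Oc1ccc(Cc2c(O)cc(O)c(Cc3ccc(O)cc3)c2CCc2ccccc2)cc1 | target

## Summary

Total step count: 10.
Longest linear sequence: 10 steps (1 → 19; compounds 2, 4 and 12 are bought).

Three steps most likely to fail, each with a fallback:

- **Step 3** (one-flask bromination, aromatisation and loss of the ester). The risk is ring over-bromination of the very electron-rich resorcinol or incomplete demethoxycarbonylation. The fallback sets out from 6: saponify and decarboxylate (aq NaOH, reflux; then HCl, 80 °C) to 5-(2-phenylethyl)cyclohexane-1,3-dione F1. Aromatise this without any halogen by catalytic dehydrogenation (Pd/C, 10 wt% Pd, mesitylene, reflux under a N2 stream). The fallback comes back to the route at 9.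

- **Step 5** (regiochemistry of the double bromination). The risk is a bromine entering between the two benzyloxy groups, giving a 2,4- instead of a 4,6-pattern. The fallback sets out from 9 and brominates the free resorcinol, where the hydroxyl groups direct more strongly and the 4,6-dihalogenation of 5-alkylresorcinols is well established (Br2, 2.0 equiv, CH2Cl2, −30 °C). This gives 4,6-dibromo-5-(2-phenylethyl)benzene-1,3-diol F2, which is then O-benzylated (BnBr, K2CO3, DMF, 50 °C). The fallback comes back to the route at 11.

- **Step 8** (second bromine–lithium exchange and addition at a position flanked by a benzyloxy group and the side chain, with an acidic diarylmethane CH2 nearby). The risk is proton transfer giving the debrominated arene, or sluggish addition. The fallback sets out from 15 and replaces the organolithium/carbinol/reduction sequence by a Negishi cross-coupling. Commercial 4-(benzyloxy)benzyl chloride is converted with Zn dust and LiCl in THF into [4-(benzyloxy)benzyl]zinc chloride F3. This is coupled with 15 using Pd(OAc)2 (2 mol%) and SPhos (4 mol%) in THF at 60 °C, which forms the diarylmethane directly. The fallback comes back to the route at 18, so steps 8 and 9 are bypassed.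

## Further compounds

F1 | step 3 | 5-(2-phenylethyl)cyclohexane-1,3-dione | O=C1CC(CCc2ccccc2)CC(=O)C1
F2 | step 5 | 4,6-dibromo-5-(2-phenylethyl)benzene-1,3-diol | Oc1cc(O)c(Br)c(CCc2ccccc2)c1Br
F3 | step 8 | [4-(benzyloxy)benzyl]zinc chloride | Cl[Zn]Cc1ccc(OCc2ccccc2)cc1
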